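**Strategy.** Ring B of the target, with its oxygenated C9 flanked by the methyl-bearing C10 and C8 and a second oxygen at C6, is the reduced image of a 4-methoxy-2,6-dimethylphenol. The route therefore rests on one disconnection, C1–C10: a phenoxide carrying a 5-bromo-2-methylpentan-2-yl chain on C5 is alkylated at its methyl-bearing ortho carbon under a chiral ammonium catalyst. That single operation closes ring A, destroys the aromaticity for good, and creates the quaternary stereocentre C10, from which C5, C8, C6 and C9 are later set by substrate control. The precursor is assembled from 2,6-dimethylhydroquinone through a Friedel–Crafts lactonisation that also tells the two phenolic oxygens apart.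

Key step: step 9

Assumption: the sense of induction of the chiral ammonium catalyst cannot be predicted, so the antipode used in step 9 is defined as whichever one delivers (S)-C10 (both are available); ring positions are given in labdane numbering (decalin C1–C10, side chain C11–C16).

**Step 1**
Reactants: 1 2,6-dimethylhydroquinone; 2 3-methylbut-2-enoic acid
Product: 3 6-hydroxy-4,4,5,7-tetramethyl-3,4-dihydro-2H-chromen-2-one
Conditions: MeSO3H, 70 °C
Reagents that add atoms: none
Why: Acid-mediated Friedel–Crafts conjugate alkylation with in-situ lactonisation (the trimethyl-lock lactone synthesis) should give a single regioisomer, because only the unhindered hydroxyl has a free ortho carbon, so the quaternary benzylic carbon (future C4) is attached beside a ring methyl and the two phenolic oxygens are told apart in the same operation.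

**Step 2**
Reactants: 3 6-hydroxy-4,4,5,7-tetramethyl-3,4-dihydro-2H-chromen-2-one
Product: 4 6-(benzyloxy)-4,4,5,7-tetramethyl-3,4-dihydro-2H-chromen-2-one
Conditions: BnBr, K2CO3, DMF, rt
Reagents that add atoms: benzyl bromide, BrCc1ccccc1
Why: Williamson etherification of the one free phenol, the hindered one that must later become the phenoxide of the key step, masks it while the other oxygen is released and methylated, and the aryl lactone is inert to carbonate.

**Step 3**
Reactants: 4 6-(benzyloxy)-4,4,5,7-tetramethyl-3,4-dihydro-2H-chromen-2-one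
Product: 5 6-(benzyloxy)-4,4,5,7-tetramethyl-3,4-dihydro-2H-chromen-2-ol (racemic lactol)
Conditions: DIBAL-H, CH2Cl2, −78 °C; aq. Rochelle salt
Reagents that add atoms: none
Why: Partial reduction of an aryl lactone with DIBAL-H at low temperature stops at the aluminium hemiacetal and should give the lactol, whose new stereocentre is irrelevant because it is destroyed in step 4.

**Step 4**
Reactants: 5 6-(benzyloxy)-4,4,5,7-tetramethyl-3,4-dihydro-2H-chromen-2-ol
Product: 6 4-(benzyloxy)-3,5-dimethyl-2-(2-methylpent-4-en-2-yl)phenol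
Conditions: Ph3PCH3Br, KOtBu, THF, 0 °C → rt
Reagents that add atoms: methyltriphenylphosphonium bromide, C[P+](c1ccccc1)(c1ccccc1)c1ccccc1.[Br-]
Why: Wittig methylenation of the open hydroxy-aldehyde form of the lactol, which the basic ylide medium makes available as its phenoxide, adds the fourth chain carbon (future C1) and releases the phenol next to the tert-alkyl group.

**Step 5**
Reactants: 6 4-(benzyloxy)-3,5-dimethyl-2-(2-methylpent-4-en-2-yl)phenol
Product: 7 2-(benzyloxy)-5-methoxy-1,3-dimethyl-4-(2-methylpent-4-en-2-yl)benzene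
Conditions: MeI, K2CO3, DMF, 40 °C
Reagents that add atoms: iodomethane, CI
Why: Williamson methylation of the only free phenol installs the C6 oxygen substituent as a base-stable methyl ether, which also shuts off seven-membered O-alkylation by this oxygen in the key step.

**Step 6**
Reactants: 7 2-(benzyloxy)-5-methoxy-1,3-dimethyl-4-(2-methylpent-4-en-2-yl)benzene
Product: 9 4-[3-(benzyloxy)-6-methoxy-2,4-dimethylphenyl]-4-methylpentan-1-ol, via B-alkyl-9-BBN borane 8 (not isolated)
Conditions: 9-BBN, THF, rt; then NaOH, H2O2, 0 °C → rt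
Reagents that add atoms: hydrogen peroxide, OO; 9-borabicyclo[3.3.1]nonane, B1C2CCCC1CCC2 (its atoms stay in 8 only)
Why: Hydroboration–oxidation with the bulky dialkylborane places boron on the terminal carbon of the monosubstituted alkene, so the primary alcohol at the future C1 should result after oxidative work-up.

**Step 7**
Reactants: 9 4-[3-(benzyloxy)-6-methoxy-2,4-dimethylphenyl]-4-methylpentan-1-ol
Product: 10 3-(5-hydroxy-2-methylpentan-2-yl)-4-methoxy-2,6-dimethylphenol
Conditions: H2 (1 atm), 10% Pd/C, EtOAc, rt
Reagents that add atoms: none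
Why: Catalytic hydrogenolysis cleaves the benzyl aryl ether under neutral conditions and leaves the methyl ether, the arene and the primary alcohol untouched.

**Step 8**
Reactants: 10 3-(5-hydroxy-2-methylpentan-2-yl)-4-methoxy-2,6-dimethylphenol
Product: 11 3-(5-bromo-2-methylpentan-2-yl)-4-methoxy-2,6-dimethylphenol
Conditions: CBr4, PPh3, CH2Cl2, 0 °C
Reagents that add atoms: carbon tetrabromide, BrC(Br)(Br)Br
Why: The Appel reaction converts the primary alcohol into the bromide under non-basic conditions, so the hindered phenol, which the phosphonium reagent cannot substitute, is never set free as a phenoxide that could cyclise prematurely.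

**Step 9**
Reactants: 11 3-(5-bromo-2-methylpentan-2-yl)-4-methoxy-2,6-dimethylphenol
Product: 12 (8aS)-4-methoxy-2,5,5,8a-tetramethyl-5,6,7,8-tetrahydronaphthalen-1(8aH)-one
Conditions: 3,4,5-trifluorophenyl-NAS bromide (N-spiro binaphthyl ammonium salt, 10 mol%, antipode giving 12), 50% aq. KOH, toluene (0.01 M), −20 → 0 °C, Ar
Reagents that add atoms: none
Why: Proposed new method: deprotonation at the interface gives the phenoxide of 11, which is carried into toluene as a tight ion pair with the C2-symmetric chiral ammonium cation, and its methyl-bearing ortho carbon C10 then displaces the primary bromide at C1 in an intramolecular SN2 step; the closest known reactions are the racemic base-mediated intramolecular ortho-alkylative dearomatisation of phenols (Ar2-6 phenoxide participation) and asymmetric phase-transfer alkylation of cyclic enolates to quaternary carbons. Ring A closes in a 6-(enolexo)-exo-tet mode, forming C1–C10. The single new stereocentre, quaternary C10, is controlled by the catalyst: the cation resting on the hindered phenoxide oxygen should screen one face of the arene so that the tether folds over the other, and the catalyst antipode is chosen to give (S)-C10. The step needs C- over O-alkylation, which is secured because O-alkylation would require an eight-membered ether and the oxygen is buried between two methyl groups and its counter-ion, while the gem-dimethyl group on C4 favours the six-membered closure. It also needs attack at C10 and not at C6, the other ring carbon next to C5 and para to the phenoxide oxygen: C6 is an alkoxy-bearing ipso position of low nucleophilicity, and closure there would force a C4 methyl into the ring plane beside the C10 methyl. The C10 methyl blocks rearomatisation, and high dilution with a strictly biphasic base should keep intermolecular alkylation and the uncatalysed racemic pathway down.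

**Step 10**
Reactants: 12 (8aS)-4-methoxy-2,5,5,8a-tetramethyl-5,6,7,8-tetrahydronaphthalen-1(8aH)-one
Product: 13 (4aS,8aS)-2,5,5,8a-tetramethyl-4a,5,6,7,8,8a-hexahydronaphthalene-1,4-dione
Conditions: 2 M aq. HCl, THF, rt → 40 °C
Reagents that add atoms: water, O
Why: Acid hydrolysis of the enol ether (protonation at C5, then loss of methanol from the hemiketal) should unmask the C6 ketone, and C5, now α to that ketone, can equilibrate toward the trans ring fusion (5S, H anti to the C10 methyl), which is made certain in step 11.

**Step 11**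
Reactants: 13 (4aS,8aS)-2,5,5,8a-tetramethyl-4a,5,6,7,8,8a-hexahydronaphthalene-1,4-dione
Product: 15 (2R,4aS,8aS)-2,5,5,8a-tetramethyloctahydronaphthalene-1,4-dione, via C8-epimeric saturated dione 14 (not isolated)
Conditions: Zn dust, AcOH, rt; then K2CO3 (cat.), MeOH, rt
Reagents that add atoms: none
Why: Zinc–acetic acid reduction is selective for the doubly activated C7=C8 bond of an ene-1,4-dione, and the carbonate equilibration then lets C8 (α to C9=O) and C5 (α to C6=O) settle under thermodynamic control, giving the trans-fused dione with the C8 methyl equatorial (8R), since an 8β-methyl would be syn-axial to the C10 methyl.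

**Step 12**
Reactants: 15 (2R,4aS,8aS)-2,5,5,8a-tetramethyloctahydronaphthalene-1,4-dione
Product: 16 (2R,4R,4aS,8aS)-4-hydroxy-2,5,5,8a-tetramethyloctahydronaphthalen-1(2H)-one
Conditions: NaBH4 (0.5 equiv), MeOH, −20 °C
Reagents that add atoms: none
Why: Borohydride reduction should be chemoselective for the C6 carbonyl, which has a methylene neighbour, over the C9 carbonyl wedged between quaternary C10 and tertiary C8, and stereoselective because the β-face of C6 is roofed by the axial 4β- and 10β-methyl groups, so hydride enters from the α-face and the axial 6β-alcohol (6R) is formed.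

**Step 13**
Reactants: 16 (2R,4R,4aS,8aS)-4-hydroxy-2,5,5,8a-tetramethyloctahydronaphthalen-1(2H)-one
Product: 17 (1R,2R,4R,4aS,8aS)-1-ethenyl-2,5,5,8a-tetramethyldecahydronaphthalene-1,4-diol
Conditions: CH2=CHMgBr (5 equiv), anhydrous CeCl3 (5 equiv), THF, −78 → 0 °C; aq. NH4Cl
Reagents that add atoms: vinylmagnesium bromide, C=C[Mg]Br
Why: Organocerium 1,2-addition copes with hindered, enolisable ketones, and after the first equivalent has deprotonated the C6 hydroxyl the vinyl group should enter along the equatorial β-face trajectory, because the axial α-face path is syn-axial to H-1α, H-5α and H-7α (the preference shown by 2,2,6-trisubstituted cyclohexanones), which places the new hydroxyl axial and sets C9 as 9α-OH (9R).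

**Step 14**
Reactants: 17 (1R,2R,4R,4aS,8aS)-1-ethenyl-2,5,5,8a-tetramethyldecahydronaphthalene-1,4-diol
Product: 18 (1R,3R,4R,4aS,8aS)-4-ethenyl-4-hydroxy-3,4a,8,8-tetramethyldecahydronaphthalen-1-yl acetate
Conditions: Ac2O, DMAP (cat.), pyridine, rt → 40 °C
Reagents that add atoms: acetic anhydride, CC(=O)OC(C)=O
Why: DMAP-catalysed acetylation should take the secondary 6β-hydroxyl only, since the tertiary 9α-hydroxyl beside quaternary C10 is too hindered to be acylated under these conditions.

**Step 15**
Reactants: 18 (1R,3R,4R,4aS,8aS)-4-ethenyl-4-hydroxy-3,4a,8,8-tetramethyldecahydronaphthalen-1-yl acetate; 19 3-bromofuran-2(5H)-one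
Product: 21 (1R,3R,4R,4aS,8aS)-4-hydroxy-3,4a,8,8-tetramethyl-4-[2-(2-oxo-2,5-dihydrofuran-3-yl)ethyl]decahydronaphthalen-1-yl acetate (CNP0205088.1), via B-alkyl-9-BBN borane 20 (not isolated)
Conditions: 9-BBN (3 equiv), THF, rt → 50 °C; then 19, PdCl2(dppf) (10 mol%), AsPh3, Cs2CO3, DMF/H2O, rt
Reagents that add atoms: 9-borabicyclo[3.3.1]nonane, B1C2CCCC1CCC2 (its atoms stay in 20 only, none in 21)
Why: Anti-Markovnikov hydroboration of the vinyl group gives the primary B-alkyl borane at C12, and B-alkyl Suzuki–Miyaura coupling with the α-bromo butenolide under mild aqueous base should form C12–C13 without touching the acetate, the tertiary alcohol or any stereocentre.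

**Compound list**

1 | 2,6-dimethylhydroquinone (2,6-dimethylbenzene-1,4-diol) | Cc1cc(O)cc(C)c1O | starting material
2 | 3-methylbut-2-enoic acid (3,3-dimethylacrylic acid) | CC(C)=CC(=O)O | starting material
3 | 6-hydroxy-4,4,5,7-tetramethyl-3,4-dihydro-2H-chromen-2-one | CC1(C)CC(=O)Oc2cc(C)c(O)c(C)c21 | intermediate
4 | 6-(benzyloxy)-4,4,5,7-tetramethyl-3,4-dihydro-2H-chromen-2-one | CC1(C)CC(=O)Oc2cc(C)c(OCc3ccccc3)c(C)c21 | intermediate
5 | 6-(benzyloxy)-4,4,5,7-tetramethyl-3,4-dihydro-2H-chromen-2-ol (racemic lactol) | CC1(C)CC(O)Oc2cc(C)c(OCc3ccccc3)c(C)c21 | intermediate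
6 | 4-(benzyloxy)-3,5-dimethyl-2-(2-methylpent-4-en-2-yl)phenol | C=CCC(C)(C)c1c(O)cc(C)c(OCc2ccccc2)c1C | intermediate
7 | 2-(benzyloxy)-5-methoxy-1,3-dimethyl-4-(2-methylpent-4-en-2-yl)benzene | C=CCC(C)(C)c1c(OC)cc(C)c(OCc2ccccc2)c1C | intermediate
8 | 9-{4-[3-(benzyloxy)-6-methoxy-2,4-dimethylphenyl]-4-methylpentyl}-9-borabicyclo[3.3.1]nonane | COc1cc(C)c(OCc2ccccc2)c(C)c1C(C)(C)CCCB1C2CCCC1CCC2 | intermediate (not isolated)
9 | 4-[3-(benzyloxy)-6-methoxy-2,4-dimethylphenyl]-4-methylpentan-1-ol | COc1cc(C)c(OCc2ccccc2)c(C)c1C(C)(C)CCCO | intermediate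
10 | 3-(5-hydroxy-2-methylpentan-2-yl)-4-methoxy-2,6-dimethylphenol | COc1cc(C)c(O)c(C)c1C(C)(C)CCCO | intermediate
11 | 3-(5-bromo-2-methylpentan-2-yl)-4-methoxy-2,6-dimethylphenol (key-step precursor) | COc1cc(C)c(O)c(C)c1C(C)(C)CCCBr | intermediate
12 | (8aS)-4-methoxy-2,5,5,8a-tetramethyl-5,6,7,8-tetrahydronaphthalen-1(8aH)-one (6-methoxy-5,7-dien-9-one, 10S) | COC1=C2C(C)(C)CCC[C@]2(C)C(=O)C(C)=C1 | intermediate
13 | (4aS,8aS)-2,5,5,8a-tetramethyl-4a,5,6,7,8,8a-hexahydronaphthalene-1,4-dione (7-ene-6,9-dione, 5S,10S) | O=C1C=C(C)C(=O)[C@@]2(C)CCCC(C)(C)[C@H]12 | intermediate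
14 | (4aS,8aS)-2,5,5,8a-tetramethyloctahydronaphthalene-1,4-dione, mixture of C8 epimers | O=C1CC(C)C(=O)[C@@]2(C)CCCC(C)(C)[C@H]12 | intermediate (not isolated)
15 | (2R,4aS,8aS)-2,5,5,8a-tetramethyloctahydronaphthalene-1,4-dione (trans-fused 6,9-dione, 8α-methyl) | O=C1C[C@@H](C)C(=O)[C@@]2(C)CCCC(C)(C)[C@H]12 | intermediate
16 | (2R,4R,4aS,8aS)-4-hydroxy-2,5,5,8a-tetramethyloctahydronaphthalen-1(2H)-one (6β-hydroxy-9-ketone) | O[C@@H]1C[C@@H](C)C(=O)[C@@]2(C)CCCC(C)(C)[C@H]12 | intermediate
17 | (1R,2R,4R,4aS,8aS)-1-ethenyl-2,5,5,8a-tetramethyldecahydronaphthalene-1,4-diol (6β,9α-diol, 9β-vinyl) | O[C@@H]1C[C@@H](C)[C@](O)(C=C)[C@@]2(C)CCCC(C)(C)[C@H]12 | intermediate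
18 | (1R,3R,4R,4aS,8aS)-4-ethenyl-4-hydroxy-3,4a,8,8-tetramethyldecahydronaphthalen-1-yl acetate | CC(=O)O[C@@H]1C[C@@H](C)[C@](O)(C=C)[C@@]2(C)CCCC(C)(C)[C@H]12 | intermediate
19 | 3-bromofuran-2(5H)-one | O=C1OCC=C1Br | starting material
20 | (1R,3R,4R,4aS,8aS)-4-[2-(9-borabicyclo[3.3.1]nonan-9-yl)ethyl]-4-hydroxy-3,4a,8,8-tetramethyldecahydronaphthalen-1-yl acetate | CC(=O)O[C@@H]1C[C@@H](C)[C@](O)(CCB3C4CCCC3CCC4)[C@@]2(C)CCCC(C)(C)[C@H]12 | intermediate (not isolated)
21 | (1R,3R,4R,4aS,8aS)-4-hydroxy-3,4a,8,8-tetramethyl-4-[2-(2-oxo-2,5-dihydrofuran-3-yl)ethyl]decahydronaphthalen-1-yl acetate (6β-acetoxy-9α-hydroxylabd-13-en-16,15-olide; 5S,6R,8R,9R,10S) | CC(=O)O[C@@H]1C[C@@H](C)[C@](O)(CCC2=CCOC2=O)[C@@]2(C)CCCC(C)(C)[C@H]12 | target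

**Totals.** Total step count: 15. Longest linear sequence: 15 steps (1 → 21; the route is fully linear).

**Steps most likely to fail**

1. Step 9 (proposed new method). The cation may discriminate the two faces of the flat phenoxide poorly, or an uncatalysed interfacial cyclisation may compete, and either would erode the enantiomeric purity. Fallback with known chemistry: setting out from 11, the cyclisation is run without chiral control (KOtBu, t-BuOH/toluene, high dilution; the established racemic phenoxide ortho-alkylation) to give the racemic dienone F1. This is resolved by preparative chromatography on a polysaccharide chiral stationary phase; the (8aS)-enantiomer is 12, where the route is rejoined, and the (8aR)-enantiomer F2 is set aside.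

2. Step 13. The vinyl group may enter from the α-face (poor facial selectivity), or the ketone may only be enolised. Fallback: setting out from 16, silylation (TESOTf, 2,6-lutidine, CH2Cl2) would give the triethylsilyl ether F3. Forcing Wittig methylenation (Ph3PCH3Br, KOtBu, toluene, 100 °C) would give the 9(11)-exocyclic alkene F4. Epoxidation with m-CPBA (NaHCO3, CH2Cl2), expected from the α-face away from the axial C10 methyl, would give the 9α,11-epoxide F5. One-carbon homologation with excess dimethylsulfonium methylide (Me3SI, n-BuLi, THF, −10 °C → rt) opens the epoxide at C11 and eliminates dimethyl sulfide to give the vinyl carbinol silyl ether F6, and TBAF (THF) returns the route at 17. Here the oxygen, not the carbon, is delivered to C9 from the α-face, so the outcome no longer depends on how carbon nucleophiles approach the ketone.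

3. Step 15. Transmetalation of the hindered alkylborane may be slow, with protodeboronation, or the bromobutenolide may decompose under the aqueous base. Fallback: setting out from 18, hydroboration–oxidation (9-BBN; NaBO3·4H2O) would give the primary alcohol F7. Swern oxidation gives the aldehyde, which closes onto the C9 hydroxyl as the spiro lactol F8. Horner–Wadsworth–Emmons olefination with diethyl (2-oxooxolan-3-yl)phosphonate (KOtBu, THF) gives the α-alkylidene lactone F9. Rhodium-catalysed migration of the exocyclic double bond into the ring (RhCl3·3H2O, EtOH, 80 °C) returns the route at 21.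

**Further compounds**

F1 | step 9 | racemic 4-methoxy-2,5,5,8a-tetramethyl-5,6,7,8-tetrahydronaphthalen-1(8aH)-one | COC1=C2C(C)(C)CCCC2(C)C(=O)C(C)=C1
F2 | step 9 | (8aR)-4-methoxy-2,5,5,8a-tetramethyl-5,6,7,8-tetrahydronaphthalen-1(8aH)-one | COC1=C2C(C)(C)CCC[C@@]2(C)C(=O)C(C)=C1
F3 | step 13 | (2R,4R,4aS,8aS)-2,5,5,8a-tetramethyl-4-[(triethylsilyl)oxy]octahydronaphthalen-1(2H)-one | CC[Si](CC)(CC)O[C@@H]1C[C@@H](C)C(=O)[C@@]2(C)CCCC(C)(C)[C@H]12
F4 | step 13 | triethylsilyl ether of the 6β-hydroxy-9(11)-exocyclic alkene | CC[Si](CC)(CC)O[C@@H]1C[C@@H](C)C(=C)[C@@]2(C)CCCC(C)(C)[C@H]12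
F5 | step 13 | triethylsilyl ether of the 6β-hydroxy-9α,11-epoxide (spiro-oxirane at C9) | CC[Si](CC)(CC)O[C@@H]1C[C@@H](C)[C@]3(CO3)[C@@]2(C)CCCC(C)(C)[C@H]12
F6 | step 13 | 6-O-triethylsilyl ether of diol 17 | CC[Si](CC)(CC)O[C@@H]1C[C@@H](C)[C@](O)(C=C)[C@@]2(C)CCCC(C)(C)[C@H]12
F7 | step 15 | (1R,3R,4R,4aS,8aS)-4-hydroxy-4-(2-hydroxyethyl)-3,4a,8,8-tetramethyldecahydronaphthalen-1-yl acetate | CC(=O)O[C@@H]1C[C@@H](C)[C@](O)(CCO)[C@@]2(C)CCCC(C)(C)[C@H]12
F8 | step 15 | spiro lactol from the C12 aldehyde and the C9 hydroxyl (anomer mixture), 6β-acetate | CC(=O)O[C@@H]1C[C@@H](C)[C@]3(CCC(O)O3)[C@@]2(C)CCCC(C)(C)[C@H]12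
F9 | step 15 | α-alkylidene-γ-butyrolactone with exocyclic C12=C13 (E/Z mixture), 6β-acetate | CC(=O)O[C@@H]1C[C@@H](C)[C@](O)(CC=C3CCOC3=O)[C@@]2(C)CCCC(C)(C)[C@H]12
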